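**Strategy.** The route rests on cutting ring B (C1–C9–C5–C6–C7–C8) of the bicyclo[3.3.1]nonane at C9–C5 and C1–C8. The key step unites two fragments in one telescoped operation: the γ-carbon (C5) of a dioxinone that carries a Sharpless-derived farnesyl epoxide is acylated by an enol-ether acid chloride (C9), and the enol-ether carbon C1 then opens the epoxide at tertiary C8. It exploits the fact that C9 is a ketone flanked by two enolisable carbons (C1, C5) and that C7–C8 maps onto the 2,3-bond of farnesol. Ring A is closed afterwards by acylketene C-acylation at C1, and the C7 oxygen is exchanged for prenyl by radical allylation and cross-metathesis.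

Key step: step 7

Remark: locants are C1 (acyl-bearing bridgehead), C2 (ketone), C3 (vinylic CH), C4 (enol carbon), C5 (CH bridgehead), C6 (CH2), C7 (prenyl-bearing CH), C8 (quaternary carbon), C9 (bridging ketone), with ring A = C1–C2–C3–C4–C5–C9; 1,3-dicarbonyl intermediates are written as one tautomer, and 13 is assumed to be an equilibrating mixture of C5 epimers.

**Step 1**
Reactants: 1 (2E,6E)-farnesol
Product: 2 (2S,3S)-2,3-epoxyfarnesol
Conditions: Ti(OiPr)4 (cat.), L-(+)-diethyl tartrate (cat.), t-BuOOH, 4 Å molecular sieves, CH2Cl2, −20 °C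
Reagents that add atoms: tert-butyl hydroperoxide, CC(C)(C)OO
Why: Sharpless asymmetric epoxidation touches only the allylic 2,3-alkene and, with the L-(+)-tartrate, should give the (2S,3S)-epoxide, which fixes the later C8 (and the C7 oxygen) configuration.

**Step 2**
Reactants: 2 (2S,3S)-2,3-epoxyfarnesol
Product: 3 epoxy iodide (CH2OH of 2 replaced by CH2I)
Conditions: PPh3, I2, imidazole, Et2O/MeCN, 0 °C
Reagents that add atoms: iodine, II
Why: Appel-type iodination of the primary alcohol proceeds by SN2 at CH2 and leaves the epoxide and both its stereocentres untouched.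

**Step 3**
Reactants: 3 epoxy iodide; 4 2,2,6-trimethyl-4H-1,3-dioxin-4-one
Product: 5 dioxinone carrying the epoxy side chain on its γ-carbon
Conditions: LiN(iPr)2, THF/DMPU, −78 °C; then 3, −78 → −20 °C
Reagents that add atoms: none
Why: γ-Alkylation of the lithium dienolate of the dioxinone (vinylogous enolate alkylation) displaces the primary iodide by SN2 and does not touch the epoxide stereocentres.

**Step 4**
Reactants: 6 methyl 4-methyl-3-oxopentanoate
Product: 7 methyl (E)-3-methoxy-4-methylpent-2-enoate
Conditions: HC(OMe)3, H2SO4 (cat.), MeOH, 60 °C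
Reagents that add atoms: trimethyl orthoformate, COC(OC)OC
Why: Acid-catalysed enol ether formation from the β-keto ester via its dimethyl ketal should give the thermodynamically preferred (E)-β-methoxy enoate.

**Step 5**
Reactants: 7 methyl (E)-3-methoxy-4-methylpent-2-enoate
Product: 8 (E)-3-methoxy-4-methylpent-2-enoic acid
Conditions: LiOH, THF/H2O, 50 °C; then 1 M HCl to pH 3, 0 °C
Reagents that add atoms: lithium hydroxide, [Li+].[OH-]
Why: Saponification of the methyl ester, in which the vinylogous-carbonate enol ether tolerates base and a cold, brief acidification.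

**Step 6**
Reactants: 8 (E)-3-methoxy-4-methylpent-2-enoic acid
Product: 9 (E)-3-methoxy-4-methylpent-2-enoyl chloride
Conditions: (COCl)2, DMF (cat.), CH2Cl2, 0 °C → rt
Reagents that add atoms: oxalyl chloride, O=C(Cl)C(=O)Cl
Why: Acid chloride formation with oxalyl chloride under Vilsmeier-type catalysis is the standard entry to β-alkoxyacryloyl chlorides.

**Step 7**
Reactants: 5 dioxinone epoxide; 9 (E)-3-methoxy-4-methylpent-2-enoyl chloride
Product: 13 ring-B hydroxy diketone (enol form), via C5-acylated dioxinone 10 (not isolated), via siloxydiene 11 (not isolated), via cyclised bis-silyl ether 12 (not isolated)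
Conditions: LiN(iPr)2 (2.1 equiv), THF, −78 °C; 9; then CH2Cl2, 2,6-lutidine, Me3SiOTf (2.2 equiv), −78 → −30 °C; then 1 M HCl, THF, 0 °C
Reagents that add atoms: water, O
Why: Proposed new method: the lithium γ-dienolate of 5 is C-acylated at C5 by 9 (the known acylation of dioxinone dienolates, here forming C9–C5), the resulting chelated enolate is O-silylated to siloxydiene 11, and Me3SiOTf then activates the trisubstituted epoxide so that C1, the β-carbon of the methyl enol ether, opens it at tertiary C8 (closest known types: silyl-triflate-mediated enol ether–epoxide cyclisation and the acylation-then-ring-closure logic of an Effenberger annulation); running both events in one flask is the untested part. Ring B, the only ring formed here, closes by a 6-endo opening of the epoxide with the nucleophilic C=C exocyclic to the new ring. C8 is set by inversion at the (S)-epoxide carbon made in step 1, C7 keeps the epoxide oxygen, and C5 and C1 stay epimerisable until step 8. The step needs C- over O-alkylation and attack by C1 rather than by C5 or the dioxinone α-carbon C3: every oxygen is capped (silyl, methyl, acetonide), C5 could only close a three- or four-membered ring, and C3 is the α-carbon of an enoate and less nucleophilic than the enol ether carbon C1. Acidic work-up hydrolyses both enol ethers and the silyl ether to give 13.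

**Step 8**
Reactants: 13 ring-B hydroxy diketone
Product: 17 7-hydroxy bicyclic trione, via bis-silyl ether 14 (not isolated), via acylketene 15 (not isolated), via silylated bicycle 16 (not isolated)
Conditions: MeC(OSiMe3)=NSiMe3, PhMe, rt; then 110 °C, 0.005 M; then 1 M HCl, THF, rt
Reagents that add atoms: none
Why: Retro-[4+2] fragmentation of the dioxinone gives an acylketene that should be C-acylated intramolecularly by the silyl enol ether carbon C1 (the ring-closing acylation of an Effenberger-type cyclisation), making C1 quaternary; ring A can only bridge the face of ring B that keeps the C7 oxygen and the homogeranyl chain equatorial, so C1 and C5 follow from C8.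

**Step 9**
Reactants: 17 7-hydroxy bicyclic trione
Product: 18 C7 thiocarbonylimidazolide
Conditions: 1,1'-thiocarbonyldiimidazole, DMAP (cat.), ClCH2CH2Cl, 60 °C
Reagents that add atoms: 1,1'-thiocarbonyldiimidazole, S=C(n1ccnc1)n1ccnc1
Why: Thiocarbonylation of the secondary C7 alcohol (the activation half of a Barton–McCombie sequence) gives a radical precursor, while any derivative of the more acidic enol OH should be cleaved again on aqueous work-up.

**Step 10**
Reactants: 18 C7 thiocarbonylimidazolide
Product: 19 7-allyl bicyclic trione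
Conditions: Bu3SnCH2CH=CH2, AIBN, PhH, 80 °C
Reagents that add atoms: allyltributylstannane, C=CC[Sn](CCCC)(CCCC)CCCC
Why: Keck radical allylation, in which the C7 radical should be trapped by the allylstannane on the exo face away from ring A, so that allyl ends equatorial (7S).

**Step 11**
Reactants: 19 7-allyl bicyclic trione
Product: 20 target
Conditions: second-generation Grubbs catalyst RuCl2(=CHPh)(PCy3)(H2IMes) (5 mol%), 2-methyl-2-butene, CH2Cl2, 35 °C
Reagents that add atoms: 2-methyl-2-butene, CC=C(C)C
Why: Olefin cross-metathesis of the monosubstituted allyl group with 2-methyl-2-butene should give the prenyl group, the trisubstituted alkenes of the homogeranyl chain being far less reactive, and no stereocentre is touched.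

**Compound list**

1 | (2E,6E)-farnesol | CC(C)=CCC/C(C)=C/CC/C(C)=C/CO | starting material
2 | (2S,3S)-2,3-epoxyfarnesol, [(2S,3S)-3-methyl-3-((3E)-4,8-dimethylnona-3,7-dien-1-yl)oxiran-2-yl]methanol | CC(C)=CCC/C(C)=C/CC[C@]1(C)O[C@H]1CO | intermediate
3 | (2S,3R)-3-(iodomethyl)-2-methyl-2-((3E)-4,8-dimethylnona-3,7-dien-1-yl)oxirane (same spatial arrangement as 2) | CC(C)=CCC/C(C)=C/CC[C@]1(C)O[C@H]1CI | intermediate
4 | 2,2,6-trimethyl-4H-1,3-dioxin-4-one | CC1=CC(=O)OC(C)(C)O1 | starting material
5 | 2,2-dimethyl-6-{2-[(2S,3S)-3-methyl-3-((3E)-4,8-dimethylnona-3,7-dien-1-yl)oxiran-2-yl]ethyl}-4H-1,3-dioxin-4-one | CC(C)=CCC/C(C)=C/CC[C@]1(C)O[C@H]1CCC2=CC(=O)OC(C)(C)O2 | intermediate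
6 | methyl 4-methyl-3-oxopentanoate | CC(C)C(=O)CC(=O)OC | starting material
7 | methyl (E)-3-methoxy-4-methylpent-2-enoate | CO/C(=C/C(=O)OC)C(C)C | intermediate
8 | (E)-3-methoxy-4-methylpent-2-enoic acid | CO/C(=C/C(=O)O)C(C)C | intermediate
9 | (E)-3-methoxy-4-methylpent-2-enoyl chloride | CO/C(=C/C(=O)Cl)C(C)C | intermediate
10 | keto-dioxinone: 5 bearing the (E)-3-methoxy-4-methylpent-2-enoyl group on the dioxinone γ-carbon C5 (both C5 epimers; lithium enolate in the flask) | CC(C)=CCC/C(C)=C/CC[C@]1(C)O[C@H]1CC(C(=O)/C=C(/OC)C(C)C)C2=CC(=O)OC(C)(C)O2 | intermediate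
11 | trimethylsilyl dienol ether of 10 (C5=C9–OSiMe3 with C1 cis to C6; 1-methoxy-3-siloxy-diene) | CC(C)=CCC/C(C)=C/CC[C@]1(C)O[C@H]1C/C(C2=CC(=O)OC(C)(C)O2)=C(/O[Si](C)(C)C)\C=C(\OC)C(C)C | intermediate
12 | cyclised bis-silyl ether: cyclohexene with C5=C9–OSiMe3, exocyclic C1=C(OMe)iPr, (7S)-OSiMe3, (8S)-methyl/homogeranyl, dioxinonyl on C5 | COC(C(C)C)=C1C(O[Si](C)(C)C)=C(C2=CC(=O)OC(C)(C)O2)C[C@H](O[Si](C)(C)C)[C@@]1(C)CC/C=C(C)/CCC=C(C)C | intermediate
13 | (3S,4S)-6-(2,2-dimethyl-4-oxo-4H-1,3-dioxin-6-yl)-4-hydroxy-3-methyl-3-((3E)-4,8-dimethylnona-3,7-dien-1-yl)-2-(2-methylpropanoyl)cyclohexan-1-one, drawn as its endocyclic enol; ring C6 (core C5) epimers | CC(C)C(=O)C1=C(O)C(C2=CC(=O)OC(C)(C)O2)C[C@H](O)[C@@]1(C)CC/C=C(C)/CCC=C(C)C | intermediate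
14 | bis(trimethylsilyl) derivative of 13 (enol oxygen and C7 oxygen silylated) | CC(C)C(=O)C1=C(O[Si](C)(C)C)C(C2=CC(=O)OC(C)(C)O2)C[C@H](O[Si](C)(C)C)[C@@]1(C)CC/C=C(C)/CCC=C(C)C | intermediate
15 | acylketene from 14 (C5–C(=O)–CH=C=O in place of the dioxinone) | CC(C)C(=O)C1=C(O[Si](C)(C)C)C(C(=O)C=C=O)C[C@H](O[Si](C)(C)C)[C@@]1(C)CC/C=C(C)/CCC=C(C)C | intermediate
16 | bis-silylated bicycle: 17 with Me3Si on the C7 oxygen and on the C4 enol oxygen | CC(C)=CCC/C(C)=C/CC[C@]1(C)[C@@H](O[Si](C)(C)C)C[C@H]2C(=O)[C@]1(C(=O)C(C)C)C(=O)C=C2O[Si](C)(C)C | intermediate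
17 | (1R,5R,7S,8S)-4,7-dihydroxy-8-methyl-8-((3E)-4,8-dimethylnona-3,7-dien-1-yl)-1-(2-methylpropanoyl)bicyclo[3.3.1]non-3-ene-2,9-dione (C7–OH equatorial, C8–Me axial) | CC(C)=CCC/C(C)=C/CC[C@]1(C)[C@@H](O)C[C@H]2C(=O)[C@]1(C(=O)C(C)C)C(=O)C=C2O | intermediate
18 | O-(C7) 1H-imidazole-1-carbothioate of 17, (1R,5R,7S,8S) | CC(C)=CCC/C(C)=C/CC[C@]1(C)[C@@H](OC(=S)n3ccnc3)C[C@H]2C(=O)[C@]1(C(=O)C(C)C)C(=O)C=C2O | intermediate
19 | (1R,5R,7S,8R)-4-hydroxy-8-methyl-8-((3E)-4,8-dimethylnona-3,7-dien-1-yl)-1-(2-methylpropanoyl)-7-(prop-2-en-1-yl)bicyclo[3.3.1]non-3-ene-2,9-dione | CC(C)=CCC/C(C)=C/CC[C@]1(C)[C@@H](CC=C)C[C@H]2C(=O)[C@]1(C(=O)C(C)C)C(=O)C=C2O | intermediate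
20 | target, (1R,5R,7S,8R) in the locants above | CC(C)=CCC/C(C)=C/CC[C@]1(C)[C@@H](CC=C(C)C)C[C@H]2C(=O)[C@]1(C(=O)C(C)C)C(=O)C=C2O | target

**Count.** Total steps: 11. Longest linear sequence: 8 steps (steps 1, 2, 3, 7, 8, 9, 10, 11).

**Steps most likely to fail**

1. Step 7 (Proposed new method). The lithium dienolate may close a cyclopropane onto the neighbouring epoxide before it is acylated. After silylation the epoxide may be opened by an oxygen or by the dioxinone α-carbon C3 instead of C1, or rearrange to a carbonyl compound. The siloxydiene may also form with the wrong double-bond geometry and fail to reach C8. The fallback sets out from 5 and comes back at 13, using two separate operations and a different nucleophile. The C-acylation of the dioxinone dienolate is run alone and keto-dioxinone 10 is isolated. Cold dilute acid hydrolyses its methyl enol ether to the diketo-dioxinone F1. F1 is then cyclised by Lewis-acid opening of the epoxide (Sc(OTf)3, CH2Cl2, or hexafluoroisopropanol as solvent) with C-alkylation of the 1,3-diketone enol at C1, a cation capture by a 1,3-dicarbonyl of known type, to give 13.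

2. Step 8. The acylketene may be captured by an oxygen of the C9 ketone and tautomerise to a fused 2-pyranone, or dimerise, instead of acylating the hindered C1. The fallback sets out from 13 and comes back at 17. Heating 13 in toluene–methanol traps the acylketene as the methyl β-keto ester F2. Ring A is then closed by an intramolecular Claisen (Dieckmann-type) condensation of the C1 enolate onto the ester with KOtBu in THF, the base-mediated closure type known for bicyclo[3.3.1]nonane-2,4,9-triones.

3. Step 3. The dienolate may be alkylated at its α- instead of its γ-carbon, or attack the epoxide. The fallback sets out from 3 and comes back at 5. The lithium enolate of methyl acetate is alkylated with 3 to give ester F3, and saponification gives acid F4. Coupling with Meldrum's acid (EDC, DMAP) gives the acyl Meldrum's acid F5, and heating F5 with acetone in toluene builds the dioxinone ring.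

Further compounds
F1 | step 7 | diketo-dioxinone: 5 bearing a 4-methyl-3-oxopentanoyl group on the γ-carbon C5 | CC(C)=CCC/C(C)=C/CC[C@]1(C)O[C@H]1CC(C(=O)CC(=O)C(C)C)C2=CC(=O)OC(C)(C)O2
F2 | step 8 | methyl β-keto ester: 13 with the dioxinonyl group replaced by a 3-methoxy-3-oxopropanoyl group | CC(C)C(=O)C1=C(O)C(C(=O)CC(=O)OC)C[C@H](O)[C@@]1(C)CC/C=C(C)/CCC=C(C)C
F3 | step 3 | methyl 3-[(2S,3S)-3-methyl-3-((3E)-4,8-dimethylnona-3,7-dien-1-yl)oxiran-2-yl]propanoate | CC(C)=CCC/C(C)=C/CC[C@]1(C)O[C@H]1CCC(=O)OC
F4 | step 3 | 3-[(2S,3S)-3-methyl-3-((3E)-4,8-dimethylnona-3,7-dien-1-yl)oxiran-2-yl]propanoic acid | CC(C)=CCC/C(C)=C/CC[C@]1(C)O[C@H]1CCC(=O)O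
F5 | step 3 | acyl Meldrum's acid from F4 (enol form) | CC(C)=CCC/C(C)=C/CC[C@]1(C)O[C@H]1CCC(O)=C2C(=O)OC(C)(C)OC2=O
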